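**Retrosynthetic overview**
1. The target is cut at C11=C12 (Wittig) into the ring B C15 trihydroxy dienal 20 and the ring A acetylenic C25 phosphonium salt 30. Salt 30 comes from the C15 enynyl phosphonium salt 25 and C10 dialdehyde 26 (C11'=C12'), and 25 from enol triflate 5 and enynol 21 (Sonogashira, C6'–C7').
2. Ring B chain: C9=C10 by Horner–Wadsworth–Emmons reaction on the C13 ketone 16; C7=C8 by Wittig reaction on epoxy aldehyde 9.
3. Feature used: in ring B the C3–O and C5–O bonds are cis-1,3 (both axial on one face) and the C5–O and C6–O bonds are trans. An oxygen nucleophile hung on O3 can therefore reach C5 only from the face opposite the oxygen of a 5,6-epoxide that lies anti to O3. The C3 tert-butyl carbonate of epoxy enone 14 does this under BF3 and forms the C5–O bond with inversion.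
4. Ring order: both carbocycles are carried in from ketoisophorone 1 through (4R,6R)-actinol 3 and the common triflate 5. The oxirane (C5, C6, O) is made in step 7 and the 1,3-dioxan-2-one (O3–C(=O)–O5) in step 12; both are opened again on the way to the triol.

Key step: step 12

Remark: locants follow carotenoid numbering, unprimed for the trihydroxy ring B half and primed for the acetylenic ring A half; the target is the (3S,5S,6S,3'R) all-E compound.
Remark: D-glucose, dialdehyde 26 and enynol 21 are taken as purchasable building blocks.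

**Route**

Step 1
Reactants: 1 ketoisophorone
Product: 2 (6R)-2,2,6-trimethylcyclohexane-1,4-dione
Conditions: ene-reductase OYE1 (cat.), NADP+ (cat.), glucose dehydrogenase (cat.), D-glucose, phosphate buffer pH 7, 30 °C
Reagents that add atoms: none
Why: Old-yellow-enzyme ene-reductases reduce the enedione C=C by trans addition of hydride and a proton from a fixed face (biocatalytic asymmetric conjugate reduction with glucose-driven cofactor recycling), which should set the methyl-bearing carbon as R.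

Step 2
Reactants: 2 (6R)-2,2,6-trimethylcyclohexane-1,4-dione
Product: 3 (4R,6R)-4-hydroxy-2,2,6-trimethylcyclohexanone
Conditions: LiBH(s-Bu)3 (L-Selectride), THF, −78 °C; then NaOH, H2O2
Reagents that add atoms: none
Why: Substrate-controlled hydride reduction: the C1 carbonyl is shielded by its quaternary and tertiary neighbours, and the bulky borohydride attacks the C4 carbonyl equatorially, away from the axial C2 methyl, so the new hydroxyl is axial and trans to the equatorial C6 methyl, i.e. (4R).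

Step 3
Reactants: 3 (4R,6R)-4-hydroxy-2,2,6-trimethylcyclohexanone
Product: 4 (4R,6R)-4-(tert-butyldimethylsilyloxy)-2,2,6-trimethylcyclohexanone
Conditions: TBSCl, imidazole, DMF, rt
Reagents that add atoms: tert-butyldimethylsilyl chloride, CC(C)(C)[Si](C)(C)Cl
Why: Standard silyl ether protection of the secondary alcohol; no stereocentre is touched.

Step 4
Reactants: 4 (4R,6R)-4-(tert-butyldimethylsilyloxy)-2,2,6-trimethylcyclohexanone
Product: 5 (4R)-4-(tert-butyldimethylsilyloxy)-2,6,6-trimethylcyclohex-1-en-1-yl trifluoromethanesulfonate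
Conditions: LiN(i-Pr)2, THF, −78 → 0 °C; PhNTf2, −78 °C → rt
Reagents that add atoms: N-phenyl-bis(trifluoromethanesulfonimide), O=S(=O)(N(c1ccccc1)S(=O)(=O)C(F)(F)F)C(F)(F)F
Why: Only one α-carbon carries hydrogen, so a single tetrasubstituted enolate forms and is O-sulfonylated (enol triflate formation); the methyl-bearing centre is erased on purpose while the silyloxy centre is kept.

Step 5
Reactants: 5 (4R)-4-(tert-butyldimethylsilyloxy)-2,6,6-trimethylcyclohex-1-en-1-yl trifluoromethanesulfonate
Product: 6 methyl (4R)-4-(tert-butyldimethylsilyloxy)-2,6,6-trimethylcyclohex-1-ene-1-carboxylate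
Conditions: Pd(OAc)2 (cat.), PPh3, CO (1 atm), MeOH, Et3N, DMF, 40 °C
Reagents that add atoms: carbon monoxide, [C-]#[O+]; methanol, CO
Why: Palladium-catalysed alkoxycarbonylation of an enol triflate (oxidative addition, CO insertion, methanolysis of the acyl-palladium species) installs C7 on the ring with the alkene position fixed.

Step 6
Reactants: 6 methyl (4R)-4-(tert-butyldimethylsilyloxy)-2,6,6-trimethylcyclohex-1-ene-1-carboxylate
Product: 7 [(4R)-4-(tert-butyldimethylsilyloxy)-2,6,6-trimethylcyclohex-1-en-1-yl]methanol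
Conditions: i-Bu2AlH, CH2Cl2, −78 → 0 °C
Reagents that add atoms: none
Why: 1,2-Reduction of the conjugated ester by an aluminium hydride gives the allylic alcohol that will direct the epoxidation; the silyl ether is inert.

Step 7
Reactants: 7 [(4R)-4-(tert-butyldimethylsilyloxy)-2,6,6-trimethylcyclohex-1-en-1-yl]methanol
Product: 8 [(1R,4S,6R)-4-(tert-butyldimethylsilyloxy)-2,2,6-trimethyl-7-oxabicyclo[4.1.0]heptan-1-yl]methanol (epoxide oxygen anti to the silyloxy group)
Conditions: Ti(OiPr)4 (cat.), D-(−)-diethyl tartrate (cat.), t-BuOOH, 4 Å MS, CH2Cl2, −20 °C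
Reagents that add atoms: tert-butyl hydroperoxide, CC(C)(C)OO
Why: Katsuki–Sharpless asymmetric epoxidation: the titanium–tartrate–peroxide complex bound to the allylic hydroxyl delivers oxygen to the C5=C6 face opposite the C3 silyloxy group, the D-(−)-tartrate being the enantiomer whose facial preference coincides with the substrate's own bias, which sets C5 and C6 together by syn addition.

Step 8
Reactants: 8 [(1R,4S,6R)-4-(tert-butyldimethylsilyloxy)-2,2,6-trimethyl-7-oxabicyclo[4.1.0]heptan-1-yl]methanol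
Product: 9 (1S,4S,6R)-4-(tert-butyldimethylsilyloxy)-2,2,6-trimethyl-7-oxabicyclo[4.1.0]heptane-1-carbaldehyde
Conditions: Dess–Martin periodinane, NaHCO3, CH2Cl2, rt
Reagents that add atoms: none
Why: Dess–Martin oxidation of the primary epoxy alcohol under buffered, non-acidic conditions gives the aldehyde without opening the epoxide; the α-carbon is quaternary and cannot epimerise.

Step 9
Reactants: 9 (1S,4S,6R)-4-(tert-butyldimethylsilyloxy)-2,2,6-trimethyl-7-oxabicyclo[4.1.0]heptane-1-carbaldehyde; 10 1-(triphenylphosphoranylidene)propan-2-one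
Product: 11 (E)-4-[(1S,4S,6R)-4-(tert-butyldimethylsilyloxy)-2,2,6-trimethyl-7-oxabicyclo[4.1.0]heptan-1-yl]but-3-en-2-one
Conditions: toluene, 90 °C
Reagents that add atoms: none
Why: Wittig olefination with a stabilised keto ylide should give the (E)-enone through the reversible, thermodynamically controlled oxaphosphetane; heating compensates for the neopentyl-type aldehyde.

Step 10
Reactants: 11 (E)-4-[(1S,4S,6R)-4-(tert-butyldimethylsilyloxy)-2,2,6-trimethyl-7-oxabicyclo[4.1.0]heptan-1-yl]but-3-en-2-one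
Product: 12 (3S,5R,6S)-5,6-epoxy-3-hydroxy-5,6-dihydro-β-ionone
Conditions: Bu4NF, THF, 0 °C → rt
Reagents that add atoms: none
Why: Fluoride-mediated cleavage of the silyl ether (Si–F bond formation) frees the C3 hydroxyl; the epoxide and the enone tolerate the weakly basic fluoride.

Step 11
Reactants: 12 (3S,5R,6S)-5,6-epoxy-3-hydroxy-5,6-dihydro-β-ionone; 13 di-tert-butyl dicarbonate
Product: 14 tert-butyl carbonate of (3S,5R,6S)-5,6-epoxy-3-hydroxy-5,6-dihydro-β-ionone
Conditions: DMAP (cat.), CH2Cl2, rt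
Reagents that add atoms: none
Why: DMAP-catalysed acylation of the secondary alcohol gives the mixed tert-butyl carbonate that serves as the tethered oxygen nucleophile.

Step 12
Reactants: 14 tert-butyl carbonate of (3S,5R,6S)-5,6-epoxy-3-hydroxy-5,6-dihydro-β-ionone
Product: 16 3,5-cyclic carbonate of (3S,5S,6S)-3,5,6-trihydroxy-5,6-dihydro-β-ionone (6-OH free), via tert-butoxydioxanylium ion 15 (not isolated)
Conditions: BF3·OEt2 (1.2 equiv), CH2Cl2, −78 → −40 °C; aq. NaHCO3
Reagents that add atoms: none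
Why: BF3 binds the epoxide oxygen and, in the half-chair that places the C3 carbonate axial, the carbonate carbonyl oxygen attacks C5 from the face opposite the breaking C5–O bond; the resulting 2-tert-butoxy-1,3-dioxan-2-ylium ion 15 loses isobutene and the boron-bound C6 oxygen is protonated on work-up. The closest known reaction type is the Lewis-acid cyclisation of epoxy tert-butyl carbonates to cyclic carbonates with inversion at the attacked carbon. The 1,3-dioxan-2-one ring closes in a 6-exo-tet mode, the C5–O(epoxide) bond being exocyclic to the forming ring, whereas attack at C6 would demand a seven-membered endo closure. C5 is the only centre that changes, and its configuration is fixed by the backside trajectory that the tether from O3 imposes; C3 and C6 keep the configurations from steps 2 and 7, so the 3,5-cis and 5,6-trans pattern follows. The step needs C5 over C6 regioselectivity and capture of the developing charge at C5 ahead of a 1,2-shift of the C1–C6 ring bond (ring contraction), 3,6-ether formation or furanoid rearrangement. The tether length, the enone that destabilises charge at C6, the acylated and therefore poorly nucleophilic O3 and the low temperature should secure this.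

Step 13
Reactants: 16 3,5-cyclic carbonate of (3S,5S,6S)-3,5,6-trihydroxy-5,6-dihydro-β-ionone; 17 triethyl phosphonoacetate
Product: 18 ethyl (2E,4E)-3-methyl-5-(ring B 3,5-carbonate, 6-OH)penta-2,4-dienoate
Conditions: NaH, THF, 0 °C → rt
Reagents that add atoms: none
Why: Horner–Wadsworth–Emmons olefination of the C9 methyl ketone with the stabilised phosphonoacetate anion should favour the (9E) alkene (dienyl residue anti to the ester in the equilibrating adduct), the minor 9Z isomer being removable by chromatography; the C6 alkoxide is axial and anti to O5 and cannot reach the carbonate.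

Step 14
Reactants: 18 ethyl (2E,4E)-3-methyl-5-(ring B 3,5-carbonate, 6-OH)penta-2,4-dienoate
Product: 19 (1S,2S,4S)-1-[(1E,3E)-5-hydroxy-3-methylpenta-1,3-dienyl]-2,6,6-trimethylcyclohexane-1,2,4-triol
Conditions: LiAlH4, THF, −20 → 0 °C; then H2O, aq. NaOH
Reagents that add atoms: none
Why: Hydride reduction takes the conjugated ester to the allylic alcohol by 1,2-addition and at the same time reduces the cyclic carbonate to methanol, which frees the C3 and C5 hydroxyls without touching a stereocentre.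

Step 15
Reactants: 19 (1S,2S,4S)-1-[(1E,3E)-5-hydroxy-3-methylpenta-1,3-dienyl]-2,6,6-trimethylcyclohexane-1,2,4-triol
Product: 20 (2E,4E)-3-methyl-5-[(1S,2S,4S)-1,2,4-trihydroxy-2,6,6-trimethylcyclohexyl]penta-2,4-dienal
Conditions: activated MnO2, acetone, rt
Reagents that add atoms: none
Why: Chemoselective allylic oxidation: MnO2 oxidises only the primary dienylic alcohol, since the secondary C3 hydroxyl is not allylic and the tertiary C5 and C6 hydroxyls cannot be oxidised.

Step 16
Reactants: 5 (4R)-4-(tert-butyldimethylsilyloxy)-2,6,6-trimethylcyclohex-1-en-1-yl trifluoromethanesulfonate; 21 (E)-3-methylpent-2-en-4-yn-1-ol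
Product: 22 (E)-5-[(4R)-4-(tert-butyldimethylsilyloxy)-2,6,6-trimethylcyclohex-1-en-1-yl]-3-methylpent-2-en-4-yn-1-ol
Conditions: Pd(PPh3)4 (cat.), CuI (cat.), i-Pr2NH, DMF, rt
Reagents that add atoms: none
Why: Sonogashira coupling: zerovalent palladium inserts into the vinyl C–OTf bond and the copper acetylide transmetalates, forming the C6'–C7' bond with the (E) geometry of the purchased enynol carried over unchanged.

Step 17
Reactants: 22 (E)-5-[(4R)-4-(tert-butyldimethylsilyloxy)-2,6,6-trimethylcyclohex-1-en-1-yl]-3-methylpent-2-en-4-yn-1-ol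
Product: 23 (E)-5-[(4R)-4-hydroxy-2,6,6-trimethylcyclohex-1-en-1-yl]-3-methylpent-2-en-4-yn-1-ol
Conditions: Bu4NF, THF, rt
Reagents that add atoms: none
Why: Fluoride-mediated desilylation as in step 10, done early so that no protecting group has to be removed from the finished polyene.

Step 18
Reactants: 23 (E)-5-[(4R)-4-hydroxy-2,6,6-trimethylcyclohex-1-en-1-yl]-3-methylpent-2-en-4-yn-1-ol
Product: 24 (1R)-4-[(E)-5-bromo-3-methylpent-3-en-1-ynyl]-3,5,5-trimethylcyclohex-3-en-1-ol
Conditions: NBS, Me2S, CH2Cl2, −20 → 0 °C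
Reagents that add atoms: N-bromosuccinimide, O=C1CCC(=O)N1Br
Why: Corey–Kim halogenation: the bromosulfonium salt activates only the allylic primary hydroxyl and bromide displaces it in an SN2 manner, so the secondary C3' alcohol and the 9'E alkene stay as they are.

Step 19
Reactants: 24 (1R)-4-[(E)-5-bromo-3-methylpent-3-en-1-ynyl]-3,5,5-trimethylcyclohex-3-en-1-ol
Product: 25 tributyl{(E)-5-[(4R)-4-hydroxy-2,6,6-trimethylcyclohex-1-en-1-yl]-3-methylpent-2-en-4-ynyl}phosphonium bromide
Conditions: PBu3, MeCN, 0 °C → rt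
Reagents that add atoms: tributylphosphine, CCCCP(CCCC)CCCC
Why: SN2 quaternisation of the phosphine by the primary allylic bromide gives the phosphonium salt with the alkene geometry retained, avoiding an allyl cation that could scramble C9'=C10'.

Step 20
Reactants: 25 tributyl{(E)-5-[(4R)-4-hydroxy-2,6,6-trimethylcyclohex-1-en-1-yl]-3-methylpent-2-en-4-ynyl}phosphonium bromide; 26 (2E,4E,6E)-2,7-dimethylocta-2,4,6-trienedial
Product: 28 (2E,4E,6E,8E,10E)-13-[(4R)-4-hydroxy-2,6,6-trimethylcyclohex-1-en-1-yl]-2,7,11-trimethyltrideca-2,4,6,8,10-pentaen-12-ynal, via tributylphosphonium ylide 27 (not isolated)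
Conditions: NaOMe, CH2Cl2, 0 °C → rt, 26 in excess (3 equiv)
Reagents that add atoms: none
Why: Wittig reaction of a semistabilised allylic trialkylphosphonium ylide, a class that gives (E)-alkenes preferentially, forms C11'=C12'; the excess of dialdehyde and the lower electrophilicity of the extended product aldehyde favour single condensation.

Step 21
Reactants: 28 (2E,4E,6E,8E,10E)-13-[(4R)-4-hydroxy-2,6,6-trimethylcyclohex-1-en-1-yl]-2,7,11-trimethyltrideca-2,4,6,8,10-pentaen-12-ynal
Product: 29 (2E,4E,6E,8E,10E)-13-[(4R)-4-hydroxy-2,6,6-trimethylcyclohex-1-en-1-yl]-2,7,11-trimethyltrideca-2,4,6,8,10-pentaen-12-yn-1-ol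
Conditions: NaBH4, MeOH/CH2Cl2, 0 °C
Reagents that add atoms: none
Why: Borohydride 1,2-reduction of the polyenal gives the primary polyenylic alcohol without affecting the polyene or the alkyne.

Step 22
Reactants: 29 (2E,4E,6E,8E,10E)-13-[(4R)-4-hydroxy-2,6,6-trimethylcyclohex-1-en-1-yl]-2,7,11-trimethyltrideca-2,4,6,8,10-pentaen-12-yn-1-ol
Product: 30 {(2E,4E,6E,8E,10E)-13-[(4R)-4-hydroxy-2,6,6-trimethylcyclohex-1-en-1-yl]-2,7,11-trimethyltrideca-2,4,6,8,10-pentaen-12-ynyl}triphenylphosphonium bromide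
Conditions: PPh3·HBr, MeOH/CH2Cl2, rt, dark
Reagents that add atoms: triphenylphosphine hydrobromide, [Br-].c1ccc(cc1)[PH+](c1ccccc1)c1ccccc1
Why: Acid-promoted ionisation of the polyenylic alcohol to a delocalised cation that triphenylphosphine captures at the terminal carbon (the standard preparation of carotenoid Wittig salts); the non-allylic C3' hydroxyl does not ionise.

Step 23
Reactants: 30 C25 triphenylphosphonium bromide; 20 (2E,4E)-3-methyl-5-[(1S,2S,4S)-1,2,4-trihydroxy-2,6,6-trimethylcyclohexyl]penta-2,4-dienal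
Product: 33 (3S,5S,6S,3'R)-7',8'-didehydro-5,6-dihydro-β,β-carotene-3,5,6,3'-tetrol (all-E), via C25 ylide 31 (not isolated), via 11Z isomer 32 (not isolated)
Conditions: NaOMe, MeOH/CH2Cl2, 0 °C → rt, dark; then heptane/EtOH, 60 °C, dark, argon
Reagents that add atoms: none
Why: Wittig olefination under methoxide conditions that tolerate free hydroxyls forms C11=C12; the hindered 11Z isomer 32 that the semistabilised ylide also gives should relax to 11E on gentle warming (clash of H–C10 with the C13 methyl), while the unhindered alkenes, including 9'E, should not equilibrate at this temperature.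

**Compound list**
1 | ketoisophorone (2,6,6-trimethylcyclohex-2-ene-1,4-dione) | CC1=CC(=O)CC(C)(C)C1=O | starting material
2 | (6R)-2,2,6-trimethylcyclohexane-1,4-dione | O=C1C(C)(C)CC(=O)C[C@H]1C | intermediate
3 | (4R,6R)-4-hydroxy-2,2,6-trimethylcyclohexanone | O=C1C(C)(C)C[C@H](O)C[C@H]1C | intermediate
4 | (4R,6R)-4-(tert-butyldimethylsilyloxy)-2,2,6-trimethylcyclohexanone | O=C1C(C)(C)C[C@H](O[Si](C)(C)C(C)(C)C)C[C@H]1C | intermediate
5 | (4R)-4-(tert-butyldimethylsilyloxy)-2,6,6-trimethylcyclohex-1-en-1-yl trifluoromethanesulfonate | CC1=C(OS(=O)(=O)C(F)(F)F)C(C)(C)C[C@H](O[Si](C)(C)C(C)(C)C)C1 | intermediate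
6 | methyl (4R)-4-(tert-butyldimethylsilyloxy)-2,6,6-trimethylcyclohex-1-ene-1-carboxylate | CC1=C(C(=O)OC)C(C)(C)C[C@H](O[Si](C)(C)C(C)(C)C)C1 | intermediate
7 | [(4R)-4-(tert-butyldimethylsilyloxy)-2,6,6-trimethylcyclohex-1-en-1-yl]methanol | CC1=C(CO)C(C)(C)C[C@H](O[Si](C)(C)C(C)(C)C)C1 | intermediate
8 | [(1R,4S,6R)-4-(tert-butyldimethylsilyloxy)-2,2,6-trimethyl-7-oxabicyclo[4.1.0]heptan-1-yl]methanol | OC[C@@]12O[C@]1(C)C[C@@H](O[Si](C)(C)C(C)(C)C)CC2(C)C | intermediate
9 | (1S,4S,6R)-4-(tert-butyldimethylsilyloxy)-2,2,6-trimethyl-7-oxabicyclo[4.1.0]heptane-1-carbaldehyde | O=C[C@@]12O[C@]1(C)C[C@@H](O[Si](C)(C)C(C)(C)C)CC2(C)C | intermediate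
10 | 1-(triphenylphosphoranylidene)propan-2-one | CC(=O)C=P(c1ccccc1)(c1ccccc1)c1ccccc1 | starting material
11 | (E)-4-[(1S,4S,6R)-4-(tert-butyldimethylsilyloxy)-2,2,6-trimethyl-7-oxabicyclo[4.1.0]heptan-1-yl]but-3-en-2-one | CC(=O)/C=C/[C@@]12O[C@]1(C)C[C@@H](O[Si](C)(C)C(C)(C)C)CC2(C)C | intermediate
12 | (3S,5R,6S)-5,6-epoxy-3-hydroxy-5,6-dihydro-β-ionone | CC(=O)/C=C/[C@@]12O[C@]1(C)C[C@@H](O)CC2(C)C | intermediate
13 | di-tert-butyl dicarbonate | CC(C)(C)OC(=O)OC(=O)OC(C)(C)C | starting material
14 | tert-butyl carbonate of (3S,5R,6S)-5,6-epoxy-3-hydroxy-5,6-dihydro-β-ionone | CC(=O)/C=C/[C@@]12O[C@]1(C)C[C@@H](OC(=O)OC(C)(C)C)CC2(C)C | intermediate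
15 | BF3-bound 2-tert-butoxy-1,3-dioxan-2-ylium ion spanning O3 and O5 | CC(=O)/C=C/[C@]1(O[B-](F)(F)F)C(C)(C)C[C@H]2C[C@]1(C)OC(OC(C)(C)C)=[O+]2 | intermediate
16 | 3,5-cyclic carbonate of (3S,5S,6S)-3,5,6-trihydroxy-5,6-dihydro-β-ionone | CC(=O)/C=C/[C@]1(O)C(C)(C)C[C@H]2C[C@]1(C)OC(=O)O2 | intermediate
17 | triethyl phosphonoacetate | CCOC(=O)CP(=O)(OCC)OCC | starting material
18 | ethyl (2E,4E)-3-methyl-5-(ring B 3,5-carbonate, 6-OH)penta-2,4-dienoate | CCOC(=O)/C=C(C)/C=C/[C@]1(O)C(C)(C)C[C@H]2C[C@]1(C)OC(=O)O2 | intermediate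
19 | (1S,2S,4S)-1-[(1E,3E)-5-hydroxy-3-methylpenta-1,3-dienyl]-2,6,6-trimethylcyclohexane-1,2,4-triol | OC/C=C(C)/C=C/[C@]1(O)C(C)(C)C[C@H](O)C[C@]1(C)O | intermediate
20 | (2E,4E)-3-methyl-5-[(1S,2S,4S)-1,2,4-trihydroxy-2,6,6-trimethylcyclohexyl]penta-2,4-dienal | O=C/C=C(C)/C=C/[C@]1(O)C(C)(C)C[C@H](O)C[C@]1(C)O | intermediate
21 | (E)-3-methylpent-2-en-4-yn-1-ol | C#C/C(C)=C/CO | starting material
22 | (E)-5-[(4R)-4-(tert-butyldimethylsilyloxy)-2,6,6-trimethylcyclohex-1-en-1-yl]-3-methylpent-2-en-4-yn-1-ol | CC1=C(C#C/C(C)=C/CO)C(C)(C)C[C@H](O[Si](C)(C)C(C)(C)C)C1 | intermediate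
23 | (E)-5-[(4R)-4-hydroxy-2,6,6-trimethylcyclohex-1-en-1-yl]-3-methylpent-2-en-4-yn-1-ol | CC1=C(C#C/C(C)=C/CO)C(C)(C)C[C@H](O)C1 | intermediate
24 | (1R)-4-[(E)-5-bromo-3-methylpent-3-en-1-ynyl]-3,5,5-trimethylcyclohex-3-en-1-ol | CC1=C(C#C/C(C)=C/CBr)C(C)(C)C[C@H](O)C1 | intermediate
25 | tributyl{(E)-5-[(4R)-4-hydroxy-2,6,6-trimethylcyclohex-1-en-1-yl]-3-methylpent-2-en-4-ynyl}phosphonium bromide | CC1=C(C#C/C(C)=C/C[P+](CCCC)(CCCC)CCCC)C(C)(C)C[C@H](O)C1.[Br-] | intermediate
26 | (2E,4E,6E)-2,7-dimethylocta-2,4,6-trienedial | O=C/C(C)=C/C=C/C=C(C)/C=O | starting material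
27 | tributylphosphonium ylide of 25 | CC1=C(C#C/C(C)=C/C=P(CCCC)(CCCC)CCCC)C(C)(C)C[C@H](O)C1 | intermediate
28 | (2E,4E,6E,8E,10E)-13-[(4R)-4-hydroxy-2,6,6-trimethylcyclohex-1-en-1-yl]-2,7,11-trimethyltrideca-2,4,6,8,10-pentaen-12-ynal | CC1=C(C#C/C(C)=C/C=C/C(C)=C/C=C/C=C(C)/C=O)C(C)(C)C[C@H](O)C1 | intermediate
29 | (2E,4E,6E,8E,10E)-13-[(4R)-4-hydroxy-2,6,6-trimethylcyclohex-1-en-1-yl]-2,7,11-trimethyltrideca-2,4,6,8,10-pentaen-12-yn-1-ol | CC1=C(C#C/C(C)=C/C=C/C(C)=C/C=C/C=C(C)/CO)C(C)(C)C[C@H](O)C1 | intermediate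
30 | C25 triphenylphosphonium bromide of 29 | CC1=C(C#C/C(C)=C/C=C/C(C)=C/C=C/C=C(C)/C[P+](c2ccccc2)(c2ccccc2)c2ccccc2)C(C)(C)C[C@H](O)C1.[Br-] | intermediate
31 | C25 triphenylphosphonium ylide of 30 | CC1=C(C#C/C(C)=C/C=C/C(C)=C/C=C/C=C(C)/C=P(c2ccccc2)(c2ccccc2)c2ccccc2)C(C)(C)C[C@H](O)C1 | intermediate
32 | 11Z isomer of the target | CC1=C(C#C/C(C)=C/C=C/C(C)=C/C=C/C=C(C)/C=C\C=C(C)\C=C\[C@]2(O)C(C)(C)C[C@H](O)C[C@]2(C)O)C(C)(C)C[C@H](O)C1 | intermediate
33 | (3S,5S,6S,3'R)-7',8'-didehydro-5,6-dihydro-β,β-carotene-3,5,6,3'-tetrol | CC1=C(C#C/C(C)=C/C=C/C(C)=C/C=C/C=C(C)/C=C/C=C(C)/C=C/[C@]2(O)C(C)(C)C[C@H](O)C[C@]2(C)O)C(C)(C)C[C@H](O)C1 | target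

**Step count**
Total: 23 steps. Longest linear sequence: 16 steps (steps 1–15, then step 23). The ring A branch runs through steps 1–4, 16–22 and 23 (12 steps).

**Steps most likely to fail**

Step 12. The transition state needs the C3 carbonate axial and syn to a C1 methyl. If that is too costly, charge building at C5 may instead be quenched by migration of the C1–C6 ring bond (ring contraction to a cyclopentyl ketone), or the tert-butyl group may be lost before the carbonyl oxygen engages. The fallback replaces tethered delivery by intermolecular hydration and sets out from 12. Dilute HClO4 in THF/H2O at 0 °C should open the protonated epoxide with water at C5, the carbon remote from the enone, with inversion, to give (3S,5S,6S)-3,5,6-trihydroxy-5,6-dihydro-β-ionone F1. Horner–Wadsworth–Emmons reaction of F1 with 17 (excess NaH, THF) should give the ethyl (2E,4E)-dienoate of the free (3S,5S,6S)-triol F2, and LiAlH4 reduction of F2 returns to the route at tetraol 19.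

Step 13. The geometry at C9=C10 may be poorly controlled on a methyl ketone, and the sodium alkoxide or the phosphonate anion may attack the carbonate. The fallback builds C7=C8 and C9=C10 in one olefination before the carbonate is made and sets out from aldehyde 9. Reaction of 9 with the anion of triethyl 3-methyl-4-phosphonocrotonate (LiN(SiMe3)2, THF, −78 → 0 °C) should give the silyl-protected (7E,9E)-epoxy dienoate F3. Bu4NF then gives the hydroxy epoxy dienoate F4, and Boc2O with DMAP gives its tert-butyl carbonate F5. BF3·OEt2 at low temperature, the same cyclisation now on a dienoate, returns to the route at 18.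

Step 23. E-selectivity at C11=C12 may be incomplete, the 9' alkene may drift towards Z during the warming, and the four free hydroxyls may consume ylide. The fallback uses a phosphonate carbanion olefination, which is E-selective without heating, and sets out from 29. Corey–Kim bromination (NBS, Me2S) should give the C25 polyenynyl bromide F6. Michaelis–Becker reaction with NaP(O)(OEt)2 in THF at 0 °C gives the C25 diethyl phosphonate F7. Deprotonation of F7 with excess NaN(SiMe3)2 in THF at −78 → 0 °C and addition of aldehyde 20 returns to the route at target 33.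

**Further compounds**
F1 | step 12 | (3S,5S,6S)-3,5,6-trihydroxy-5,6-dihydro-β-ionone | CC(=O)/C=C/[C@]1(O)C(C)(C)C[C@H](O)C[C@]1(C)O
F2 | step 12 | ethyl (2E,4E)-3-methyl-5-[(1S,2S,4S)-1,2,4-trihydroxy-2,6,6-trimethylcyclohexyl]penta-2,4-dienoate | CCOC(=O)/C=C(C)/C=C/[C@]1(O)C(C)(C)C[C@H](O)C[C@]1(C)O
F3 | step 13 | ethyl (2E,4E)-5-[(1S,4S,6R)-4-(tert-butyldimethylsilyloxy)-2,2,6-trimethyl-7-oxabicyclo[4.1.0]heptan-1-yl]-3-methylpenta-2,4-dienoate | CCOC(=O)/C=C(C)/C=C/[C@@]12O[C@]1(C)C[C@@H](O[Si](C)(C)C(C)(C)C)CC2(C)C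
F4 | step 13 | ethyl (2E,4E)-5-[(1S,4S,6R)-4-hydroxy-2,2,6-trimethyl-7-oxabicyclo[4.1.0]heptan-1-yl]-3-methylpenta-2,4-dienoate | CCOC(=O)/C=C(C)/C=C/[C@@]12O[C@]1(C)C[C@@H](O)CC2(C)C
F5 | step 13 | tert-butyl carbonate of F4 | CCOC(=O)/C=C(C)/C=C/[C@@]12O[C@]1(C)C[C@@H](OC(=O)OC(C)(C)C)CC2(C)C
F6 | step 23 | (1R)-4-[(3E,5E,7E,9E,11E)-13-bromo-3,7,12-trimethyltrideca-3,5,7,9,11-pentaen-1-ynyl]-3,5,5-trimethylcyclohex-3-en-1-ol | CC1=C(C#C/C(C)=C/C=C/C(C)=C/C=C/C=C(C)/CBr)C(C)(C)C[C@H](O)C1
F7 | step 23 | diethyl {(2E,4E,6E,8E,10E)-13-[(4R)-4-hydroxy-2,6,6-trimethylcyclohex-1-en-1-yl]-2,7,11-trimethyltrideca-2,4,6,8,10-pentaen-12-ynyl}phosphonate | CC1=C(C#C/C(C)=C/C=C/C(C)=C/C=C/C=C(C)/CP(=O)(OCC)OCC)C(C)(C)C[C@H](O)C1
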